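The cyclohexa-2,5-dienone ring (C1 carbonyl, C2 propenyl, C4 quaternary, C5 methoxy) is cut at C2–C3 and C4–C5. The key step exploits two features: the C5(OMe)=C6–C1=O vinylogous ester is the footprint of a 1,1-dimethoxy-3-silyloxydiene, and the C2=C3 double bond next to C4 marks where a sulfinyl group has departed. One zinc-mediated [4+2] addition of an allyl-bearing silyloxy ketene acetal diene to an enantiopure (Z)-β-sulfinyl-α-methoxy enone therefore closes the ring, sets C4 and, after loss of silanol, methanol and sulfenic acid, gives the 4-acetyl dienone. Allyl isomerisation and benzylation–dehydration of the acetyl group complete the target.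

Key step: step 7

Assumption: the route is written for the sulfoxide enantiomer that gives (4R)-15 through the zinc chelate in step 7, and for the diethyl tartrate enantiomer that delivers this sulfoxide in step 4.

Step 1
Reactants: 1 3,3-dimethoxybutan-2-one
Product: 2 3-methoxybut-3-en-2-one
Conditions: TsOH·H2O (cat.), hydroquinone (trace), neat, 140 °C, MeOH distilled off; distillation, used at once
Reagents that add atoms: none
Why: Acid-catalysed β-elimination of methanol from the ketal through its oxocarbenium ion, which can lose a proton only from the adjacent methyl group, gives the enol ether, and continuous removal of methanol drives the equilibrium.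

Step 2
Reactants: 2 3-methoxybut-3-en-2-one
Product: 4 (Z)-4-bromo-3-methoxybut-3-en-2-one, via 3,4-dibromo-3-methoxybutan-2-one 3 (not isolated)
Conditions: Br2 (1.0 equiv), CH2Cl2, −78 °C; then Et3N (1.2 equiv), −78 °C to rt
Reagents that add atoms: bromine, BrBr
Why: Electrophilic bromination of the enol ether double bond gives the α-bromo ether 3, whose labile tertiary bromide departs with a C4 proton under Et3N (bromination–dehydrobromination) to give the β-bromo enone with bromine trans to the acetyl group, the less hindered (Z) isomer.

Step 3
Reactants: 4 (Z)-4-bromo-3-methoxybut-3-en-2-one; 5 4-methylbenzenethiol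
Product: 6 (Z)-3-methoxy-4-[(4-methylphenyl)sulfanyl]but-3-en-2-one
Conditions: 5 (1.0 equiv), Et3N (1.1 equiv), CH2Cl2, 0 °C to rt
Reagents that add atoms: none
Why: Conjugate addition of the thiolate to the β-carbon of the enone and expulsion of bromide (vinylic addition–elimination) gives the vinylogous thioester with retention of geometry, the isomer with sulfur trans to acetyl also being the thermodynamic one.

Step 4
Reactants: 6 (Z)-3-methoxy-4-[(4-methylphenyl)sulfanyl]but-3-en-2-one
Product: 7 (Z)-3-methoxy-4-[(4-methylphenyl)sulfinyl]but-3-en-2-one
Conditions: Ti(OiPr)4 (1 equiv), diethyl tartrate (2 equiv, the antipode that furnishes the sulfoxide needed in step 7), H2O (1 equiv), cumene hydroperoxide (1.1 equiv), CH2Cl2, −20 °C; recrystallisation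
Reagents that add atoms: cumene hydroperoxide, CC(C)(OO)c1ccccc1
Why: In this Kagan–Modena sulfoxidation the water-modified titanium tartrate peroxo complex delivers one oxygen atom to one lone pair of sulfur, which sets the sulfur stereocentre by discrimination between the aryl and alkenyl substituents, stops at the sulfoxide and leaves the enone untouched, and recrystallisation of the sulfoxide should raise its enantiomeric purity.

Step 5
Reactants: 8 pent-4-enoyl chloride; 9 1,1-dimethoxyethene
Product: 10 1,1-dimethoxyhepta-1,6-dien-3-one
Conditions: 9 (2.1 equiv), Et2O, 0 °C to rt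
Reagents that add atoms: none
Why: C-acylation of the electron-rich ketene acetal by the acid chloride and loss of a proton from the dimethoxycarbenium ion gives the acylketene acetal, while the second equivalent of 9 takes up HCl as methyl acetate and chloromethane so that the acid-sensitive product survives.

Step 6
Reactants: 10 1,1-dimethoxyhepta-1,6-dien-3-one
Product: 11 (3Z)-1,1-dimethoxy-3-(trimethylsilyloxy)hepta-1,3,6-triene
Conditions: Me3SiOTf (1.1 equiv), Et3N (1.3 equiv), Et2O, 0 °C; filtration and bulb-to-bulb distillation under argon, used directly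
Reagents that add atoms: trimethylsilyl trifluoromethanesulfonate, C[Si](C)(C)OS(=O)(=O)C(F)(F)F
Why: Soft enolisation (O-silylation, then deprotonation at the only α-CH2 group) gives the silyl dienol ether, and the (Z) geometry with the silyloxy group cis to the allylic CH2 is favoured because it places the allyl group on the outside of the s-cis diene.

Step 7
Reactants: 7 (Z)-3-methoxy-4-[(4-methylphenyl)sulfinyl]but-3-en-2-one (the enantiomer that furnishes 15); 11 (3Z)-1,1-dimethoxy-3-(trimethylsilyloxy)hepta-1,3,6-triene
Product: 15 (4R)-4-acetyl-4,5-dimethoxy-2-(prop-2-enyl)cyclohexa-2,5-dienone, via silyl enol ether cycloadduct 12 (not isolated), via sulfinyl trimethoxy ketone 13 (not isolated), via sulfinyl methoxy enone 14 (not isolated)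
Conditions: 11 (1.5 equiv), ZnBr2 (1.5 equiv), CH2Cl2, −78 to −20 °C; aq. citric acid–THF, 0 °C; then Et3N (cat.), CH2Cl2, rt
Reagents that add atoms: none
Why: ZnBr2 bridges the sulfinyl oxygen and the neighbouring methoxy oxygen of 7 in a six-membered chelate, which holds the S=O bond syn-coplanar with the alkene, leaves the tolyl group over one π-face and activates the enone. The allyl-bearing CH terminus of the diene, made nucleophilic by both methoxy groups and the silyloxy group, bonds to the sulfinyl-bearing β-carbon and the zinc enolate carbon then bonds to the dimethoxy terminus, so the six-membered ring closes by a suprafacial [4+2] cycloaddition or, at the polar limit, by Mukaiyama–Michael addition followed by 6-(enolexo)-exo-trig capture of the dimethoxycarbenium ion. The closest known reaction types are Lewis-acid-promoted Diels–Alder reactions of 1,1-dialkoxy-3-silyloxybutadienes and of enantiopure sulfinyl-substituted enones and quinones. C4 is the only stereocentre that persists and is fixed as (R) by approach of the diene to the face anti to the tolyl group of the chelated sulfoxide of the required handedness, whereas the centres at C2 and C3 are erased later in the same flask. The regiochemistry that is needed follows from matched polarisation, the acetyl group making the sulfinyl-bearing carbon the electrophilic site and the diene donors making the CH terminus the nucleophilic one. On work-up the silyl enol ether 12 is hydrolysed to ketone 13, the β,β-dimethoxy ketone loses methanol to give 14 with one methoxy group necessarily left on C5, and the β-sulfinyl ketone loses 4-methylbenzenesulfenic acid across C2–C3, so the auxiliary leaves no trace.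

Step 8
Reactants: 15 (4R)-4-acetyl-4,5-dimethoxy-2-(prop-2-enyl)cyclohexa-2,5-dienone
Product: 16 (4R)-4-acetyl-4,5-dimethoxy-2-[(E)-prop-1-enyl]cyclohexa-2,5-dienone
Conditions: RuHCl(CO)(PPh3)3 (5 mol %), toluene, 80 °C
Reagents that add atoms: none
Why: Ruthenium hydride addition to the terminal alkene and β-hydride elimination (transition-metal-catalysed alkene isomerisation) move the double bond into conjugation with the dienone under thermodynamic control, which gives the (E)-propenyl group, while the neutral aprotic medium avoids deacylative aromatisation and leaves C4 untouched.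

Step 9
Reactants: 16 (4R)-4-acetyl-4,5-dimethoxy-2-[(E)-prop-1-enyl]cyclohexa-2,5-dienone; 17 4-(chloromethyl)-1,2-dimethoxybenzene
Product: 20 (4S)-4-[1-(3,4-dimethoxyphenyl)-2-hydroxypropan-2-yl]-4,5-dimethoxy-2-[(E)-prop-1-enyl]cyclohexa-2,5-dienone (both carbinol epimers), via (3,4-dimethoxybenzyl)magnesium chloride 18 (not isolated), via (3,4-dimethoxybenzyl)cerium dichloride 19 (not isolated)
Conditions: 17, Mg turnings, THF, 0 °C; anhydrous CeCl3, THF, −78 °C; then 16, −78 °C; AcOH, −78 °C
Reagents that add atoms: none
Why: Grignard reagent 18 is transmetallated to the weakly basic, oxophilic organocerium reagent 19, which adds 1,2 to the acetyl carbonyl (organocerium addition, assisted by chelation of cerium between the ketone and C4 methoxy oxygens) in preference to the deactivated vinylogous ester carbonyl at C1, the new carbinol centre arising under chelation control as an epimer mixture that does not matter because step 10 makes it planar, and the cold acetic acid quench forestalls retro-aldol loss of the side chain from the alkoxide.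

Step 10
Reactants: 20 (4S)-4-[1-(3,4-dimethoxyphenyl)-2-hydroxypropan-2-yl]-4,5-dimethoxy-2-[(E)-prop-1-enyl]cyclohexa-2,5-dienone
Product: 21 (4S)-4-[(E)-1-(3,4-dimethoxyphenyl)prop-1-en-2-yl]-4,5-dimethoxy-2-[(E)-prop-1-enyl]cyclohexa-2,5-dienone
Conditions: methyl N-(triethylammoniosulfonyl)carbamate (2 equiv), toluene, 50 °C
Reagents that add atoms: none
Why: Burgess dehydration proceeds through the sulfamate ester and a syn-elimination that removes a benzylic hydrogen to give the conjugated trisubstituted styrene, the aryl group lying anti to the bulky quaternary C4 in the transition state so that the (E) alkene results, and the absence of a free carbocation protects the doubly allylic C4 ether from rearrangement.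

Compound list
1 | 3,3-dimethoxybutan-2-one | CC(=O)C(C)(OC)OC | starting material
2 | 3-methoxybut-3-en-2-one | CC(=O)C(=C)OC | intermediate
3 | 3,4-dibromo-3-methoxybutan-2-one (racemic) | CC(=O)C(Br)(OC)CBr | intermediate
4 | (Z)-4-bromo-3-methoxybut-3-en-2-one | CC(=O)/C(OC)=C/Br | intermediate
5 | 4-methylbenzenethiol | Cc1ccc(S)cc1 | starting material
6 | (Z)-3-methoxy-4-[(4-methylphenyl)sulfanyl]but-3-en-2-one | CC(=O)/C(OC)=C/Sc1ccc(C)cc1 | intermediate
7 | (Z)-3-methoxy-4-[(4-methylphenyl)sulfinyl]but-3-en-2-one (single enantiomer; configuration at sulfur not encoded in the SMILES of 7, 12–14, F4 and F5) | CC(=O)/C(OC)=C/S(=O)c1ccc(C)cc1 | intermediate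
8 | pent-4-enoyl chloride | C=CCCC(Cl)=O | starting material
9 | 1,1-dimethoxyethene | C=C(OC)OC | starting material
10 | 1,1-dimethoxyhepta-1,6-dien-3-one | C=CCCC(=O)C=C(OC)OC | intermediate
11 | (3Z)-1,1-dimethoxy-3-(trimethylsilyloxy)hepta-1,3,6-triene | COC(OC)=C/C(O[Si](C)(C)C)=C/CC=C | intermediate
12 | 1-[1,2,2-trimethoxy-6-[(4-methylphenyl)sulfinyl]-5-(prop-2-enyl)-4-(trimethylsilyloxy)cyclohex-3-en-1-yl]ethanone, endo adduct with allyl cis to acetyl and sulfinyl cis to the 1-methoxy group | C=CC[C@@H]1[C@@H](S(=O)c2ccc(C)cc2)[C@](OC)(C(C)=O)C(OC)(OC)C=C1O[Si](C)(C)C | intermediate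
13 | 4-acetyl-4,5,5-trimethoxy-3-[(4-methylphenyl)sulfinyl]-2-(prop-2-enyl)cyclohexanone, relative configuration as in 12 | C=CC[C@@H]1[C@@H](S(=O)c2ccc(C)cc2)[C@](OC)(C(C)=O)C(OC)(OC)CC1=O | intermediate
14 | 4-acetyl-4,5-dimethoxy-3-[(4-methylphenyl)sulfinyl]-2-(prop-2-enyl)cyclohex-5-enone (ring numbered as in the target), relative configuration as in 12 | C=CC[C@@H]1[C@@H](S(=O)c2ccc(C)cc2)[C@](OC)(C(C)=O)C(OC)=CC1=O | intermediate
15 | (4R)-4-acetyl-4,5-dimethoxy-2-(prop-2-enyl)cyclohexa-2,5-dienone | C=CCC1=C[C@](OC)(C(C)=O)C(OC)=CC1=O | intermediate
16 | (4R)-4-acetyl-4,5-dimethoxy-2-[(E)-prop-1-enyl]cyclohexa-2,5-dienone | C/C=C/C1=C[C@](OC)(C(C)=O)C(OC)=CC1=O | intermediate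
17 | 4-(chloromethyl)-1,2-dimethoxybenzene | COc1ccc(CCl)cc1OC | starting material
18 | (3,4-dimethoxybenzyl)magnesium chloride | COc1ccc(C[Mg]Cl)cc1OC | intermediate
19 | (3,4-dimethoxybenzyl)cerium dichloride | COc1ccc(C[Ce](Cl)Cl)cc1OC | intermediate
20 | (4S)-4-[1-(3,4-dimethoxyphenyl)-2-hydroxypropan-2-yl]-4,5-dimethoxy-2-[(E)-prop-1-enyl]cyclohexa-2,5-dienone, both carbinol epimers; same spatial arrangement at C4 as in 16, the descriptor changes because the side-chain carbon no longer outranks C5 | C/C=C/C1=C[C@](OC)(C(C)(O)Cc2ccc(OC)c(OC)c2)C(OC)=CC1=O | intermediate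
21 | (4S)-4-[(E)-1-(3,4-dimethoxyphenyl)prop-1-en-2-yl]-4,5-dimethoxy-2-[(E)-prop-1-enyl]cyclohexa-2,5-dienone | C/C=C/C1=C[C@](OC)(/C(C)=C/c2ccc(OC)c(OC)c2)C(OC)=CC1=O | target

Total step count: 10. Longest linear sequence: 8 steps (steps 1–4, then 7–10); the diene arm (steps 5 and 6) joins at step 7.

Steps most likely to fail

Step 7. Three things may go wrong. The polar pathway may stop after conjugate addition because the hindered enolate does not close onto the dimethoxy terminus. Facial discrimination may erode if zinc binds the acetyl and methoxy oxygens instead of the sulfinyl–methoxy pair. The product may aromatise by losing its acetyl group during the elimination phase. The fallback separates the leaving group from the source of asymmetry. It sets out from bromo enone 4 and diene 11, which would be joined in a catalyst-controlled Diels–Alder reaction under a triflimide-activated chiral oxazaborolidinium Lewis acid (CH2Cl2, −78 °C). The catalyst antipode would be chosen to give the (4R) series. Citric acid work-up would give 4-acetyl-3-bromo-4,5,5-trimethoxy-2-(prop-2-enyl)cyclohexanone F1. DBU (CH2Cl2, 0 °C) would then remove HBr across C2–C3 and methanol across C5–C6, and the route is rejoined at 15.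

Step 4. Oxygen transfer to the electron-poor sulfur of the vinylogous thioester may be slow, and enantioselection may be insufficient because both sulfur substituents are sp2 carbons; recrystallisation may not correct this. The fallback fixes the sulfur configuration by an Andersen-type displacement and sets out from 4.
- Luche reduction (NaBH4, CeCl3·7H2O, MeOH, −40 °C) would give (Z)-4-bromo-3-methoxybut-3-en-2-ol F2.
- Silylation (tBuMe2SiCl, imidazole, DMF) would give (Z)-1-bromo-3-(tert-butyldimethylsilyloxy)-2-methoxybut-1-ene F3.
- Bromine–lithium exchange (tBuLi, 2 equiv, Et2O, −78 °C) would give a vinyllithium held by the cis methoxy group. It would attack diastereopure menthyl 4-methylbenzenesulfinate of the required handedness with inversion at sulfur and retention at the alkene, giving (Z)-3-(tert-butyldimethylsilyloxy)-2-methoxy-1-[(4-methylphenyl)sulfinyl]but-1-ene F4.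
- Bu4NF in THF would free (Z)-3-methoxy-4-[(4-methylphenyl)sulfinyl]but-3-en-2-ol F5.
- MnO2 in CH2Cl2 would oxidise the allylic alcohol, and the route is rejoined at 7.

Step 9. Wurtz coupling may consume the benzylic halide during Grignard formation. The tertiary alkoxide may fragment by a retro-aldol process driven by aromatisation of the ring. Part of the reagent may attack the C1 carbonyl. The later dehydration may also give some of the unconjugated or (Z) alkene. The fallback replaces addition and dehydration (steps 9 and 10) by a Julia–Kocienski olefination, in which the alkoxide is consumed at once by Smiles rearrangement. It sets out from 17 and 16.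
- 17 with 1-phenyl-1H-tetrazole-5-thiol and Et3N in THF would give 5-[(3,4-dimethoxybenzyl)sulfanyl]-1-phenyl-1H-tetrazole F6.
- H2O2 with (NH4)6Mo7O24·4H2O (cat.) in EtOH would give 5-[(3,4-dimethoxybenzyl)sulfonyl]-1-phenyl-1H-tetrazole F7.
- KHMDS added to F7 and 16 in DME at −60 °C (Barbier mode) would give the (E)-styrene directly, with the aryl group placed away from the quaternary carbon, and the route is rejoined at 21.

Further compounds
F1 | step 7 | 4-acetyl-3-bromo-4,5,5-trimethoxy-2-(prop-2-enyl)cyclohexanone (bromine cis to the C4 methoxy group, allyl cis to acetyl) | C=CC[C@@H]1[C@@H](Br)[C@](OC)(C(C)=O)C(OC)(OC)CC1=O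
F2 | step 4 | (Z)-4-bromo-3-methoxybut-3-en-2-ol (racemic) | CC(O)/C(OC)=C/Br
F3 | step 4 | (Z)-1-bromo-3-(tert-butyldimethylsilyloxy)-2-methoxybut-1-ene (racemic) | CC(O[Si](C)(C)C(C)(C)C)/C(OC)=C/Br
F4 | step 4 | (Z)-3-(tert-butyldimethylsilyloxy)-2-methoxy-1-[(4-methylphenyl)sulfinyl]but-1-ene (both carbinol epimers) | CC(O[Si](C)(C)C(C)(C)C)/C(OC)=C/S(=O)c1ccc(C)cc1
F5 | step 4 | (Z)-3-methoxy-4-[(4-methylphenyl)sulfinyl]but-3-en-2-ol (both carbinol epimers) | CC(O)/C(OC)=C/S(=O)c1ccc(C)cc1
F6 | step 9 | 5-[(3,4-dimethoxybenzyl)sulfanyl]-1-phenyl-1H-tetrazole | COc1ccc(CSc2nnnn2-c2ccccc2)cc1OC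
F7 | step 9 | 5-[(3,4-dimethoxybenzyl)sulfonyl]-1-phenyl-1H-tetrazole | COc1ccc(CS(=O)(=O)c2nnnn2-c2ccccc2)cc1OC
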